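## Retrosynthetic overview

- The last step is O-demethylation of the methyl tetronate; before that, one B-alkyl Suzuki coupling joins a tetronate-bearing alkylborane to an (E)-2-bromoalkene that carries the bis-furan.
- The (E)-trisubstituted alkene comes from propyne via (E)-2-bromo-1-iodopropene, used in two successive stereoretentive couplings (C–I first, then C–Br).
- The (Z)-ylidene tetronate comes from aldol–dehydration of lithiated 4-methoxy-3-methylfuran-2(5H)-one with (R)-2-methylpent-4-enal.
- Key step: enantioselective Zr-catalysed methylalumination/oxidation of one vinyl group of symmetric penta-1,4-diene sets the only stereocentre and leaves the other vinyl group as the coupling handle.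
- No ring is constructed: both furans come from furan-3-carbaldehyde and 3-(bromomethyl)furan (joined by C5 lithiation/alkylation), and the butenolide from 3-methyltetronic acid.

Assumption: penta-1,4-diene, propyne, 3-methyltetronic acid and 3-(bromomethyl)furan are taken as catalogue chemicals. The stereocentre in the target SMILES is read as (R), with 5-ylidene (Z) and chain alkene (E).

## Route

**Step 1 (key step)**
Reactants: 1, penta-1,4-diene (3 equiv)
Product: 2, (2R)-2-methylpent-4-en-1-ol
Conditions: Me3Al (limiting), (−)-(NMI)2ZrCl2 (3–5 mol%; the catalyst enantiomer that gives the 2R alcohol), MAO (cat.), CH2Cl2, 0 °C to rt; then O2, 0 °C; aqueous work-up. Expected crude ee is roughly 75–80% (typical for this reaction class), so the minor (S)-alcohol is removed as its acetate with Amano PS lipase/vinyl acetate.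
Reagents that add atoms: trimethylaluminium, C[Al](C)C (adds CH3); dioxygen, O=O (adds O)
Why: Negishi ZACA reaction: face-selective insertion of one of the two equivalent vinyl groups into the chiral zirconocene–CH3 bond puts CH3 on C2 and Al on C1, and O2 converts C–Al to C–OH with the C2 configuration retained, while excess diene suppresses double reaction.

**Step 2**
Reactants: 2, (2R)-2-methylpent-4-en-1-ol
Product: 3, (2R)-2-methylpent-4-enal
Conditions: (COCl)2, DMSO, CH2Cl2, −78 °C; i-Pr2NEt, −78 to −30 °C; cold pH 7 work-up; used at once as a cold concentrated solution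
Reagents that add atoms: none
Why: Swern oxidation with a hindered base and cold neutral work-up gives the α-branched aldehyde without epimerisation, and immediate use avoids loss by volatility.

**Step 3**
Reactants: 4, 3-methyltetronic acid (4-hydroxy-3-methylfuran-2(5H)-one)
Product: 5, 4-methoxy-3-methylfuran-2(5H)-one
Conditions: Me2SO4, K2CO3, acetone, reflux
Reagents that add atoms: dimethyl sulfate, COS(=O)(=O)OC (adds CH3)
Why: O-alkylation of the vinylogous acid with a hard methylating agent protects the acidic OH so that C5 can be deprotonated.

**Step 4**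
Reactants: 5, 4-methoxy-3-methylfuran-2(5H)-one; 3, (2R)-2-methylpent-4-enal
Product: 6, (5Z)-4-methoxy-3-methyl-5-[(2R)-2-methylpent-4-en-1-ylidene]furan-2(5H)-one
Conditions: LDA, THF, −78 °C; add 3, −78 °C; MsCl, Et3N, −78 to 0 °C; DBU, 0 °C to rt (one pot)
Reagents that add atoms: none
Why: Aldol addition of the C5 lithio-tetronate, in-situ mesylation and E1cB elimination give the ylidene; the Z isomer is favoured because the side chain avoids the 4-OMe group, and the adjacent stereocentre is not touched.

**Step 5**
Reactants: 7, furan-3-carbaldehyde; 8, 3-(bromomethyl)furan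
Product: 9, 5-(furan-3-ylmethyl)furan-3-carbaldehyde
Conditions: lithium morpholide (morpholine, n-BuLi), THF, −78 °C; s-BuLi, −78 °C; add 8, −78 °C to rt; aq NH4Cl
Reagents that add atoms: none
Why: In-situ α-amino alkoxide protection of the aldehyde with the bulky morpholide steers lithiation to the remote C5 position, and the furyllithium is alkylated by the benzylic-type bromide to give the 2,4-disubstituted furan; work-up releases the aldehyde.

**Step 6**
Reactants: 9, 5-(furan-3-ylmethyl)furan-3-carbaldehyde
Product: 10, 4-ethenyl-2-(furan-3-ylmethyl)furan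
Conditions: Ph3PCH3Br, KOt-Bu, THF, 0 °C to rt
Reagents that add atoms: methyltriphenylphosphonium bromide, [Br-].C[P+](c1ccccc1)(c1ccccc1)c1ccccc1 (adds CH2)
Why: Wittig methylenation of the heteroaryl aldehyde; the product is used promptly because vinylfurans polymerise.

**Step 7**
Reactants: 11, propyne
Product: 12, (E)-2-bromo-1-iodoprop-1-ene
Conditions: IBr, CH2Cl2, −78 to −20 °C, dark
Reagents that add atoms: iodine monobromide, BrI (adds I and Br)
Why: Anti (trans) Markovnikov halogen addition through the iodonium ion places I on the terminal carbon and Br on the methyl-bearing carbon, with the two halogens trans.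

**Step 8**
Reactants: 10, 4-ethenyl-2-(furan-3-ylmethyl)furan; 12, (E)-2-bromo-1-iodoprop-1-ene (1.5 equiv)
Product: 13, 4-[(3E)-4-bromopent-3-en-1-yl]-2-(furan-3-ylmethyl)furan
Conditions: 9-BBN, THF, 0 °C to rt; then 12, PdCl2(dppf) (5 mol%), AsPh3, Cs2CO3, DMF/H2O, rt, dark
Reagents that add atoms: none (9-BBN delivers only H)
Why: Proposed new method: anti-Markovnikov hydroboration of the vinylfuran followed by B-alkyl Suzuki–Miyaura coupling that should occur only at the unhindered C–I bond (oxidative addition far faster than at the α-methyl C–Br) with retention of geometry; the risk is β-bromide loss from the β-bromovinyl–Pd intermediate, countered by fast room-temperature transmetalation, and the closest known chemistry is B-alkyl Suzuki coupling of vinyl iodides and sequential chemoselective couplings of (E)-1-halo-2-iodoalkenes.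

**Step 9**
Reactants: 6, (5Z)-4-methoxy-3-methyl-5-[(2R)-2-methylpent-4-en-1-ylidene]furan-2(5H)-one; 13, 4-[(3E)-4-bromopent-3-en-1-yl]-2-(furan-3-ylmethyl)furan
Product: 14, (5Z)-5-[(2R,6E)-9-[5-(furan-3-ylmethyl)furan-3-yl]-2,6-dimethylnon-6-en-1-ylidene]-4-methoxy-3-methylfuran-2(5H)-one
Conditions: 6, 9-BBN, THF, 0 °C to rt; then 13, Pd(OAc)2/SPhos (5/10 mol%), aq K3PO4, THF, rt to 40 °C
Reagents that add atoms: none (9-BBN delivers only H)
Why: 9-BBN hydroborates only the terminal alkene of 6 (the conjugated ylidene and lactone are inert), and the B-alkyl Suzuki–Miyaura coupling with the 2-bromoalkene proceeds with retention, so the new chain ends up trans to the furylethyl chain (6E).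

**Step 10**
Reactants: 14, the methyl tetronate from step 9
Product: 15, (5Z)-5-[(2R,6E)-9-[5-(furan-3-ylmethyl)furan-3-yl]-2,6-dimethylnon-6-en-1-ylidene]-4-hydroxy-3-methylfuran-2(5H)-one (target)
Conditions: n-PrSLi, HMPA/THF, 0 °C to rt; cold pH 3 citrate work-up
Reagents that add atoms: none
Why: SN2 demethylation of the vinylogous methyl ester by thiolate releases the tetronate anion under non-acidic, non-oxidising conditions that the furans, both alkenes and the stereocentre tolerate.

## Compound list

1 | penta-1,4-diene | C=CCC=C | starting material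
2 | (2R)-2-methylpent-4-en-1-ol | OC[C@H](C)CC=C | intermediate
3 | (2R)-2-methylpent-4-enal | O=C[C@H](C)CC=C | intermediate
4 | 3-methyltetronic acid (4-hydroxy-3-methylfuran-2(5H)-one) | CC1=C(O)COC1=O | starting material
5 | 4-methoxy-3-methylfuran-2(5H)-one | CC1=C(OC)COC1=O | intermediate
6 | (5Z)-4-methoxy-3-methyl-5-[(2R)-2-methylpent-4-en-1-ylidene]furan-2(5H)-one | CC1=C(OC)/C(=C/[C@H](C)CC=C)OC1=O | intermediate
7 | furan-3-carbaldehyde | O=Cc1ccoc1 | starting material
8 | 3-(bromomethyl)furan | BrCc1ccoc1 | starting material
9 | 5-(furan-3-ylmethyl)furan-3-carbaldehyde | O=Cc1coc(Cc2ccoc2)c1 | intermediate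
10 | 4-ethenyl-2-(furan-3-ylmethyl)furan | C=Cc1coc(Cc2ccoc2)c1 | intermediate
11 | propyne | CC#C | starting material
12 | (E)-2-bromo-1-iodoprop-1-ene | C/C(Br)=C\I | intermediate
13 | 4-[(3E)-4-bromopent-3-en-1-yl]-2-(furan-3-ylmethyl)furan | C/C(Br)=C\CCc1coc(Cc2ccoc2)c1 | intermediate
14 | (5Z)-5-[(2R,6E)-9-[5-(furan-3-ylmethyl)furan-3-yl]-2,6-dimethylnon-6-en-1-ylidene]-4-methoxy-3-methylfuran-2(5H)-one | CC1=C(OC)/C(=C/[C@H](C)CCC/C(C)=C/CCc2coc(Cc3ccoc3)c2)OC1=O | intermediate
15 | (5Z)-5-[(2R,6E)-9-[5-(furan-3-ylmethyl)furan-3-yl]-2,6-dimethylnon-6-en-1-ylidene]-4-hydroxy-3-methylfuran-2(5H)-one | CC1=C(O)/C(=C/[C@H](C)CCC/C(C)=C/CCc2coc(Cc3ccoc3)c2)OC1=O | target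

## Summary

Total steps: 10.
Longest linear sequence: 5 steps (1 → 2 → 3 → 6 → 14 → 15 through steps 1, 2, 4, 9, 10; equally 7 → 9 → 10 → 13 → 14 → 15 through steps 5, 6, 8, 9, 10).

Steps most likely to fail, each with a fallback that changes the approach:

1. **Step 1** (modest intrinsic ee, mono- versus double carboalumination, volatile substrate and product). Fallback: make 2 by lipase desymmetrisation of 2-methylpropane-1,3-diol to the monoacetate, then tosylation, vinyl-cuprate displacement and deacetylation. This gives the same alcohol in high ee at the cost of three extra steps.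
2. **Step 8** (β-bromide elimination to propyne, or double coupling on the dihaloalkene). Fallback: drop the dihaloalkene and use alkyne hydrometalation instead. Couple the same B-alkyl-9-BBN with 1-bromopropyne to give 2-(furan-3-ylmethyl)-4-(pent-3-yn-1-yl)furan, then Schwartz hydrozirconation (equilibrated to Zr on the methyl-bearing carbon) and I2 to give the (E)-2-iodoalkene analogue of 13 for step 9.
3. **Step 4** (volatile, epimerisable aldehyde 3; one-pot aldol/mesylation/elimination). Fallback: reverse the order of events. Hydroborate 2 (as its TBS ether) and couple it with 13 first, then deprotect, oxidise the non-volatile long-chain alcohol and perform the tetronate aldol–dehydration last. This is less convergent but removes the volatile C6 aldehyde.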